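**Assumptions:** The target is achiral. Its only axis is the biaryl bond, which has a single ortho substituent on each ring, so it is not configurationally stable and there are no stereocentres to set. 4-Bromo-1,2-bis(benzyloxy)benzene is treated as commercially available (otherwise it is one step from 4-bromocatechol and BnBr).

## Retrosynthetic overview
1. Giganteone A is a malabaricone C dimer. The catechol ring of one unit is joined, ortho to its alkyl chain, to C-3 of the 2,6-dihydroxyphenyl ketone ring of the other unit.
2. The target comes from global O-demethylation/debenzylation of a hexa-protected dimer. That dimer comes from a biomimetic oxidative cross-coupling: the free catechol of monomer A is oxidised to an o-quinone and arylated by the electron-rich 2,6-dimethoxyaryl ketone ring of monomer B. No halide or boron handle is needed.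
3. Monomer B (catechol as dibenzyl ether) is a 2,6-dimethoxyphenyl ketone made from 2,6-dimethoxyphenyllithium and a Weinreb amide. Monomer A, with the free catechol, is obtained from B by hydrogenolysis.
4. The Weinreb amide chain comes from 8-nonenoic acid by Weinreb amide formation, then hydroboration and an alkyl–aryl Suzuki coupling with the dibenzyl-protected bromocatechol.
5. All three rings are commercial. The only ring–ring bond made is the biaryl, and it is formed in Step 5.

## Route

**Step 1**
Reactants: 1 (non-8-enoic acid); 2 (N,O-dimethylhydroxylamine hydrochloride)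
Product: 3 (N-methoxy-N-methylnon-8-enamide)
Conditions: (COCl)2, cat. DMF, CH2Cl2, 0 °C→rt; then 2, pyridine, 0 °C→rt
Reagents that add atoms: none beyond reactant 2 (CNOC·HCl)
Why: Acid chloride formation followed by aminolysis gives the Weinreb amide, which later stops at the ketone stage (no stereocentre).

**Step 2**
Reactants: 3; 4 (4-bromo-1,2-bis(benzyloxy)benzene)
Product: 5 (9-[3,4-bis(benzyloxy)phenyl]-N-methoxy-N-methylnonanamide)
Conditions: (i) 9-BBN (1.1 equiv), THF, 0 °C→rt, 2 h; (ii) 4, Pd(dppf)Cl2 (5 mol%), 3 M aq. K3PO4, THF, 60 °C
Reagents that add atoms: none beyond reactant 4 (the 9-BBN boron is lost)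
Why: Anti-Markovnikov hydroboration of the terminal alkene followed by B-alkyl Suzuki–Miyaura coupling (sp3–sp2) installs the saturated C8 chain on the aryl ring and leaves the benzyl ethers and amide intact.

**Step 3**
Reactants: 5; 6 (1,3-dimethoxybenzene)
Product: 7 (9-[3,4-bis(benzyloxy)phenyl]-1-(2,6-dimethoxyphenyl)nonan-1-one)
Conditions: 6 (2 equiv), n-BuLi (2 equiv), THF, 0 °C, 2 h; cool to −78 °C, add 5, warm to 0 °C; aq. NH4Cl
Reagents that add atoms: none beyond reactant 6
Why: Directed ortho-lithiation between the two OMe groups, then addition to the Weinreb amide (stable chelated tetrahedral intermediate) gives the ketone with no over-addition.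

**Step 4**
Reactants: 7
Product: 8 (1-(2,6-dimethoxyphenyl)-9-(3,4-dihydroxyphenyl)nonan-1-one)
Conditions: H2 (1 atm), 10% Pd/C, EtOAc/EtOH 1:1, rt, 2 h
Reagents that add atoms: none
Why: Catalytic hydrogenolysis removes both benzyl ethers. The 2,6-dimethoxyaryl ketone is twisted out of conjugation and survives.

**Step 5**
Reactants: 8 (catechol, added slowly); 7 (nucleophile, 3 equiv)
Product: 9 (hexa-protected dimer: 1-(2,6-dimethoxyphenyl)-9-{2-[3-(9-(3,4-bis(benzyloxy)phenyl)nonanoyl)-2,4-dimethoxyphenyl]-4,5-dihydroxyphenyl}nonan-1-one)
Conditions: Ag2O (1.2 equiv), 4 Å MS, HFIP/CH2Cl2 1:4, 0 °C→rt; 8 added by syringe pump over 2 h to the stirred mixture of 7 and Ag2O; then aq. Na2S2O4 work-up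
Reagents that add atoms: none (Ag2O is only the oxidant)
Why: Proposed new method: Ag2O oxidises catechol 8 to the 4-alkyl-o-quinone, and the doubly activated C-3 of the 2,6-dimethoxyaryl ketone ring of 7 (ortho to one OMe, para to the other, meta to the acyl group) attacks C-5 of the quinone. C-5 is the position β to the C-1 carbonyl and adjacent to the alkyl group, where dopamine-quinone-type electrophiles are attacked by thiols, amines and indoles. Tautomerisation then rearomatises to the biaryl catechol. HFIP hydrogen-bond activation, excess nucleophile and slow addition (to keep free quinone and catechol low) suppress quinone-methide formation and over-oxidation, and the reductive work-up returns any biaryl quinone to the catechol. The closest known chemistry is nucleophilic 1,4-addition to o-quinones and oxidative arene–catechol cross-dehydrogenative coupling.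

**Step 6**
Reactants: 9
Product: 10 (Giganteone A)
Conditions: BBr3 (12 equiv, 1 M in CH2Cl2), pentamethylbenzene (6 equiv), CH2Cl2, −78 °C→rt, 12 h; MeOH then H2O quench
Reagents that add atoms: none (O–Me and O–Bn become O–H on work-up)
Why: BBr3 cleaves all four aryl methyl ethers and both benzyl ethers (ether demethylation). Pentamethylbenzene traps benzyl cations so the electron-rich catechols are not benzylated. The biaryl and the chelated ketones are untouched, and the product is achiral.

## Compound list
1 | non-8-enoic acid | C=CCCCCCCC(=O)O | starting material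
2 | N,O-dimethylhydroxylamine hydrochloride | CNOC.Cl | starting material
3 | N-methoxy-N-methylnon-8-enamide | C=CCCCCCCC(=O)N(C)OC | intermediate
4 | 4-bromo-1,2-bis(benzyloxy)benzene | Brc1ccc(OCc2ccccc2)c(OCc2ccccc2)c1 | starting material
5 | 9-[3,4-bis(benzyloxy)phenyl]-N-methoxy-N-methylnonanamide | CON(C)C(=O)CCCCCCCCc1ccc(OCc2ccccc2)c(OCc2ccccc2)c1 | intermediate
6 | 1,3-dimethoxybenzene | COc1cccc(OC)c1 | starting material
7 | 9-[3,4-bis(benzyloxy)phenyl]-1-(2,6-dimethoxyphenyl)nonan-1-one | COc1cccc(OC)c1C(=O)CCCCCCCCc1ccc(OCc2ccccc2)c(OCc2ccccc2)c1 | intermediate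
8 | 9-(3,4-dihydroxyphenyl)-1-(2,6-dimethoxyphenyl)nonan-1-one | COc1cccc(OC)c1C(=O)CCCCCCCCc1ccc(O)c(O)c1 | intermediate
9 | hexa-protected dimer (biaryl) | COc1cccc(OC)c1C(=O)CCCCCCCCc1cc(O)c(O)cc1-c1ccc(OC)c(C(=O)CCCCCCCCc2ccc(OCc3ccccc3)c(OCc3ccccc3)c2)c1OC | intermediate
10 | Giganteone A | O=C(CCCCCCCCc1cc(O)c(O)cc1-c1ccc(O)c(C(=O)CCCCCCCCc2ccc(O)c(O)c2)c1O)c1c(O)cccc1O | target

**Total steps:** 6
**Longest linear sequence:** 6 (1→3→5→7→8→9→10)

**Three steps most likely to fail**
1. **Step 5, oxidative cross-coupling.** Risks are wrong regiochemistry on the quinone (C-6 instead of C-5), attack at the quinone-methide benzylic carbon, competing arylation by the veratrole-type ring, and over-oxidation of the biaryl catechol.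
   - Fallback: convert to a conventional Suzuki–Miyaura biaryl synthesis. Make the ring-A aryl bromide by regioselective bromination of a benzyl-protected catechol monomer, make the ring-B arylboronate by lithiation/borylation of the 2,6-dimethoxyaryl ketone, couple them, and then deprotect.
2. **Step 2, B-alkyl Suzuki with a Weinreb amide.** Risks are 9-BBN reduction of the amide and sluggish coupling with an electron-rich aryl bromide.
   - Fallback: build the chain by Sonogashira coupling of non-8-ynoic Weinreb amide with 4-iodo-1,2-bis(benzyloxy)benzene (or 4-iodoveratrole), add the aryllithium, and reduce the alkyne with H2 over Pd/C. Hydrogenolysis then gives the free-catechol monomer directly, and the veratryl analogue serves as the nucleophile partner.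
3. **Step 6, global BBr3 deprotection.** Risks are incomplete cleavage of the 2,6-dimethoxy ketone pair, benzylation of the catechols, and decomposition of the polyphenol.
   - Fallback: redo Steps 3–5 with bis-MOM-protected resorcinol rings (ortho-lithiation of 1,3-bis(MOM-oxy)benzene) and remove the MOM groups with HCl/MeOH in the final step.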